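## Retrosynthetic overview

1. Target 38 ⇒ macrocyclic alcohol 35 by acylation of C4–OH with 3-methylbut-2-enoyl chloride 36 and removal of two silyl ethers.
2. 35 ⇒ acyclic ynal 33 by a Ni(cod)2/carbene-catalysed reductive alkyne–aldehyde coupling (C3–C4). This closes the eleven-membered carbocycle last and sets C4 and the E C2=C3 alkene.
3. 33 ⇒ aldehyde 18 (fragment A) + ester-stabilised ylide 29 (fragment B) by an E-selective Wittig reaction (C9=C10).
4. 18 ⇒ quaternary C1 from invertive alkynylalane opening of Sharpless epoxide 10; C14 from CBS reduction of enone 4.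
5. 29 ⇒ the oxirane (C5, C6; the first ring formed) by Sharpless epoxidation of allylic alcohol 23, built from propane-1,3-diol.

Atom labels used below: ring C1 (quaternary, methyl) – C2=C3 – C4 (O-acyl) – C5 (oxirane, methyl) – C6 (oxirane CH) – C7 – C8 – C9 (bears C18H2OH) = C10 – C11 – back to C1; side chain C12–C13–C14(OH)–C15(=C16H2)–C17H3. The target is 1S,4R,5R,6S,14R with E C2=C3 and C8/C11 cis on C9=C10.

## Fragment A

Step 1
Reactants: 1 pent-4-ynoic acid
Product: 2 N-methoxy-N-methylpent-4-ynamide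
Conditions: MeNH(OMe)·HCl, EDC·HCl, N-methylmorpholine, CH2Cl2, 0 °C → rt
Reagents that add atoms: N,O-dimethylhydroxylamine hydrochloride, CNOC.Cl
Why: Carbodiimide amide coupling gives the Weinreb amide, which stops acyl substitution at the ketone stage in the next step.

Step 2
Reactants: 2 N-methoxy-N-methylpent-4-ynamide; 3 prop-1-en-2-ylmagnesium bromide
Product: 4 2-methylhept-1-en-6-yn-3-one
Conditions: 3 (2.3 equiv), THF, −78 → 0 °C; inverse quench into cold 1 M HCl
Reagents that add atoms: none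
Why: Weinreb ketone synthesis: the chelated tetrahedral adduct survives until the acidic quench, so only one isopropenyl group is transferred (a second equivalent of 3 is consumed by the alkyne C–H, which is restored on quench).

Step 3
Reactants: 4 2-methylhept-1-en-6-yn-3-one
Product: 5 (3R)-2-methylhept-1-en-6-yn-3-ol
Conditions: (S)-2-methyl-CBS-oxazaborolidine (20 mol %), catecholborane, toluene, −78 °C; MeOH, then aq. NaOH
Reagents that add atoms: none
Why: Corey–Bakshi–Shibata reduction: with isopropenyl as the large group the (S)-oxazaborolidine delivers hydride to the face that gives the (R)-carbinol (C14), and catecholborane at −78 °C leaves the alkyne and alkene untouched.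

Step 4
Reactants: 5 (3R)-2-methylhept-1-en-6-yn-3-ol
Product: 6 (3R)-3-(tert-butyldimethylsilyloxy)-2-methylhept-1-en-6-yne
Conditions: TBSCl, imidazole, DMF, rt
Reagents that add atoms: tert-butyldimethylsilyl chloride, CC(C)(C)[Si](C)(C)Cl
Why: Imidazole-promoted silylation protects C14–OH through the organoaluminium, oxidation and coupling steps.

Step 5
Reactants: 6 (3R)-3-(tert-butyldimethylsilyloxy)-2-methylhept-1-en-6-yne
Product: 9 (2E,6R)-6-(tert-butyldimethylsilyloxy)-3,7-dimethylocta-2,7-dien-1-ol, via alkenyldimethylalane 7 (not isolated), via lithium alkenylalanate 8 (not isolated)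
Conditions: AlMe3 (2.5 equiv), Cp2ZrCl2 (20 mol %), CH2Cl2, 0 °C → rt; volatiles removed; n-BuLi, THF, −78 °C; (CH2O)n, → rt; aq. potassium sodium tartrate
Reagents that add atoms: trimethylaluminium, C[Al](C)C; paraformaldehyde (as formaldehyde), C=O
Why: Negishi Cp2ZrCl2-catalysed carboalumination adds methyl and aluminium syn across the terminal alkyne with methyl on the internal carbon, and the alanate is hydroxymethylated with retention, which fixes the E trisubstituted alkene.

Step 6
Reactants: 9 (2E,6R)-6-(tert-butyldimethylsilyloxy)-3,7-dimethylocta-2,7-dien-1-ol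
Product: 10 [(2R,3R)-3-[(3R)-3-(tert-butyldimethylsilyloxy)-4-methylpent-4-en-1-yl]-3-methyloxiran-2-yl]methanol
Conditions: Ti(OiPr)4 (10 mol %), D-(−)-diethyl tartrate (12 mol %), t-BuOOH, 4 Å MS, CH2Cl2, −20 °C
Reagents that add atoms: tert-butyl hydroperoxide, CC(C)(C)OO
Why: Sharpless asymmetric epoxidation: D-(−)-tartrate delivers oxygen to the face of the E allylic alcohol that gives the (2R,3R)-epoxide, and only the alkene with a free allylic hydroxyl reacts.

Step 7
Reactants: 11 ethynyltrimethylsilane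
Product: 13 diethyl[(trimethylsilyl)ethynyl]aluminium, via lithium (trimethylsilyl)acetylide 12 (not isolated)
Conditions: n-BuLi, toluene, 0 °C; Et2AlCl, 0 °C → rt; solution used directly
Reagents that add atoms: diethylaluminium chloride, CC[Al](Cl)CC
Why: Deprotonation followed by lithium-to-aluminium transmetalation gives the Lewis-acidic alkynylalane needed for the directed epoxide opening.

Step 8
Reactants: 10 [(2R,3R)-3-[(3R)-3-(tert-butyldimethylsilyloxy)-4-methylpent-4-en-1-yl]-3-methyloxiran-2-yl]methanol; 13 diethyl[(trimethylsilyl)ethynyl]aluminium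
Product: 15 (2S,3R,6R)-6-(tert-butyldimethylsilyloxy)-3-ethynyl-3,7-dimethyloct-7-ene-1,2-diol, via C-silylated diol 14 (not isolated)
Conditions: 13 (3 equiv), toluene, 0 °C → rt; aq. potassium sodium tartrate; crude in MeOH, K2CO3 (0.3 equiv), rt
Reagents that add atoms: none
Why: Hydroxyl-directed alkynylalane epoxide opening: the aluminium alkoxide activates the oxirane and the alkynyl group attacks the tertiary carbon (best able to carry positive charge) with inversion, which sets the all-carbon quaternary centre C1 as R; K2CO3/MeOH then removes the C-silyl group.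

Step 9
Reactants: 15 (2S,3R,6R)-6-(tert-butyldimethylsilyloxy)-3-ethynyl-3,7-dimethyloct-7-ene-1,2-diol
Product: 16 (2R,5R)-5-(tert-butyldimethylsilyloxy)-2-ethynyl-2,6-dimethylhept-6-enal
Conditions: NaIO4, THF/pH 7 buffer, 0 °C → rt
Reagents that add atoms: none
Why: Periodate glycol cleavage removes the terminal carbon and leaves the α-quaternary aldehyde, which has no α-hydrogen and cannot epimerise.

Step 10
Reactants: 16 (2R,5R)-5-(tert-butyldimethylsilyloxy)-2-ethynyl-2,6-dimethylhept-6-enal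
Product: 17 (3R,6S)-3-(tert-butyldimethylsilyloxy)-6-ethynyl-8-methoxy-2,6-dimethylocta-1,7-diene (E/Z mixture)
Conditions: Ph3P(CH2OMe)Cl (3 equiv), KN(SiMe3)2, THF, −78 → 0 °C
Reagents that add atoms: (methoxymethyl)triphenylphosphonium chloride, COC[P+](c1ccccc1)(c1ccccc1)c1ccccc1.[Cl-]
Why: Wittig methoxymethylenation adds the one carbon (C10) that is missing between the quaternary centre and the future alkene; this ylide reacts well with hindered aldehydes.

Step 11
Reactants: 17 (3R,6S)-3-(tert-butyldimethylsilyloxy)-6-ethynyl-8-methoxy-2,6-dimethylocta-1,7-diene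
Product: 18 (3S,6R)-6-(tert-butyldimethylsilyloxy)-3-ethynyl-3,7-dimethyloct-7-enal (fragment A)
Conditions: 1 M HCl, THF, 0 °C → rt
Reagents that add atoms: water, O
Why: Acid-catalysed enol ether hydrolysis gives the homologated aldehyde under conditions short and mild enough for the secondary silyl ether.

## Fragment B

Step 12
Reactants: 19 propane-1,3-diol
Product: 20 3-(4-methoxybenzyloxy)propan-1-ol
Conditions: NaH, PMBCl, Bu4NI (cat.), THF, 0 °C → rt (diol in threefold excess)
Reagents that add atoms: 4-methoxybenzyl chloride, COc1ccc(CCl)cc1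
Why: Williamson ether synthesis with excess diol gives the mono-ether.

Step 13
Reactants: 20 3-(4-methoxybenzyloxy)propan-1-ol
Product: 21 3-(4-methoxybenzyloxy)propanal
Conditions: TEMPO (10 mol %), PhI(OAc)2, CH2Cl2, rt
Reagents that add atoms: none
Why: Oxoammonium (TEMPO) oxidation stops at the aldehyde and is mild enough to avoid β-elimination of the ether.

Step 14
Reactants: 21 3-(4-methoxybenzyloxy)propanal
Product: 22 ethyl (2E)-5-(4-methoxybenzyloxy)-2-methylpent-2-enoate
Conditions: Ph3P=C(Me)CO2Et, CH2Cl2, rt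
Reagents that add atoms: ethyl 2-(triphenyl-λ5-phosphanylidene)propanoate, CCOC(=O)C(C)=P(c1ccccc1)(c1ccccc1)c1ccccc1
Why: Wittig olefination with an ester-stabilised ylide is E-selective and gives the trans relation of C4 and C7 needed in the epoxide.

Step 15
Reactants: 22 ethyl (2E)-5-(4-methoxybenzyloxy)-2-methylpent-2-enoate
Product: 23 (2E)-5-(4-methoxybenzyloxy)-2-methylpent-2-en-1-ol
Conditions: i-Bu2AlH, CH2Cl2, −78 °C; aq. potassium sodium tartrate
Reagents that add atoms: none
Why: Aluminium hydride 1,2-reduction of the enoate gives the allylic alcohol without touching the alkene.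

Step 16
Reactants: 23 (2E)-5-(4-methoxybenzyloxy)-2-methylpent-2-en-1-ol
Product: 24 [(2S,3S)-3-[2-(4-methoxybenzyloxy)ethyl]-2-methyloxiran-2-yl]methanol
Conditions: Ti(OiPr)4 (10 mol %), L-(+)-diethyl tartrate (12 mol %), t-BuOOH, 4 Å MS, CH2Cl2, −20 °C
Reagents that add atoms: tert-butyl hydroperoxide, CC(C)(C)OO
Why: Sharpless asymmetric epoxidation: L-(+)-tartrate delivers oxygen to the face of the (E)-2-methyl allylic alcohol that gives the (2S,3S)-epoxide, which is C5 and C6 of the target.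

Step 17
Reactants: 24 [(2S,3S)-3-[2-(4-methoxybenzyloxy)ethyl]-2-methyloxiran-2-yl]methanol
Product: 25 (2S,3S)-3-[2-(4-methoxybenzyloxy)ethyl]-2-methyl-2-(triethylsilyloxymethyl)oxirane
Conditions: Et3SiCl, imidazole, CH2Cl2, 0 °C
Reagents that add atoms: chlorotriethylsilane, CC[Si](Cl)(CC)CC
Why: Silylation; the primary triethylsilyl ether is chosen because it can later be oxidised directly to the aldehyde (step 24).

Step 18
Reactants: 25 (2S,3S)-3-[2-(4-methoxybenzyloxy)ethyl]-2-methyl-2-(triethylsilyloxymethyl)oxirane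
Product: 26 2-[(2S,3S)-3-methyl-3-(triethylsilyloxymethyl)oxiran-2-yl]ethan-1-ol
Conditions: DDQ, CH2Cl2/pH 7 buffer, 0 °C
Reagents that add atoms: none
Why: Oxidative cleavage of the 4-methoxybenzyl ether by DDQ; the buffer protects the epoxide and the silyl ether from acid.

Step 19
Reactants: 26 2-[(2S,3S)-3-methyl-3-(triethylsilyloxymethyl)oxiran-2-yl]ethan-1-ol
Product: 27 (2S,3S)-3-(2-iodoethyl)-2-methyl-2-(triethylsilyloxymethyl)oxirane
Conditions: I2, PPh3, imidazole, CH2Cl2, 0 °C
Reagents that add atoms: iodine, II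
Why: Appel-type iodination converts the primary alcohol to the iodide faster than the hindered trisubstituted epoxide can react.

Step 20
Reactants: 27 (2S,3S)-3-(2-iodoethyl)-2-methyl-2-(triethylsilyloxymethyl)oxirane
Product: 29 ethyl 4-[(2S,3S)-3-methyl-3-(triethylsilyloxymethyl)oxiran-2-yl]-2-(triphenyl-λ5-phosphanylidene)butanoate (fragment B), via phosphonium iodide 28 (not isolated)
Conditions: Ph3P=CHCO2Et, MeCN, 70 °C; then aq. NaOH, CH2Cl2, 0 °C
Reagents that add atoms: ethyl 2-(triphenyl-λ5-phosphanylidene)acetate, CCOC(=O)C=P(c1ccccc1)(c1ccccc1)c1ccccc1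
Why: C-alkylation of the stabilised ylide by the primary iodide gives the α-alkyl phosphonium salt, and deprotonation regenerates an ester-stabilised ylide that already carries C8.

## Union and endgame

Step 21
Reactants: 18 (3S,6R)-6-(tert-butyldimethylsilyloxy)-3-ethynyl-3,7-dimethyloct-7-enal; 29 ethyl 4-[(2S,3S)-3-methyl-3-(triethylsilyloxymethyl)oxiran-2-yl]-2-(triphenyl-λ5-phosphanylidene)butanoate
Product: 30 ethyl (2E,5S,8R)-8-(tert-butyldimethylsilyloxy)-5-ethynyl-5,9-dimethyl-2-[2-[(2S,3S)-3-methyl-3-(triethylsilyloxymethyl)oxiran-2-yl]ethyl]deca-2,9-dienoate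
Conditions: toluene, 90 °C
Reagents that add atoms: none
Why: Wittig olefination with an α-alkyl ester-stabilised ylide is E-selective (ester trans to the C11 chain), which places C8 and C11 cis on C9=C10 as in the target.

Step 22
Reactants: 30 the (2E)-enoate
Product: 31 (2E,5S,8R)-8-(tert-butyldimethylsilyloxy)-5-ethynyl-5,9-dimethyl-2-[2-[(2S,3S)-3-methyl-3-(triethylsilyloxymethyl)oxiran-2-yl]ethyl]deca-2,9-dien-1-ol
Conditions: i-Bu2AlH, CH2Cl2, −78 °C; aq. potassium sodium tartrate
Reagents that add atoms: none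
Why: Aluminium hydride 1,2-reduction turns the ester into the C18 hydroxymethyl group; silyl ethers, epoxide and alkyne are inert at −78 °C.

Step 23
Reactants: 31 the allylic alcohol
Product: 32 tert-butyldiphenylsilyl ether of 31 at C18–O
Conditions: TBDPSCl, imidazole, CH2Cl2, rt
Reagents that add atoms: tert-butyl(chloro)diphenylsilane, CC(C)(C)[Si](Cl)(c1ccccc1)c1ccccc1
Why: Silylation with the robust diphenylsilyl group protects C18–OH so that the triethylsilyl groups can later be removed selectively.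

Step 24
Reactants: 32 the tris-silyl ether
Product: 33 (2R,3S)-3-[(3E,6S,9R)-9-(tert-butyldimethylsilyloxy)-3-(tert-butyldiphenylsilyloxymethyl)-6-ethynyl-6,10-dimethylundeca-3,10-dien-1-yl]-2-methyloxirane-2-carbaldehyde
Conditions: (COCl)2, DMSO, CH2Cl2, −78 → −40 °C; Et3N, → 0 °C
Reagents that add atoms: none
Why: Swern oxidation: chlorodimethylsulfonium chloride cleaves the unhindered primary Et3Si–O bond selectively and the alkoxysulfonium salt collapses to the aldehyde, which has no α-hydrogen to epimerise.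

Step 25
Reactants: 33 the epoxy ynal
Product: 35 macrocyclic alcohol (target skeleton with free C4–OH and the silyl ethers at C14 and C18), via macrocyclic triethylsilyl ether 34 (not isolated)
Conditions: Ni(cod)2 (20 mol %), (4R,5R)-1,3-bis(2-cyclohexylphenyl)-4,5-diphenylimidazolinium BF4 (20 mol %), KOt-Bu (20 mol %), Et3SiH (3 equiv), THF, 2 mM by syringe pump, rt; then HF·pyridine, pyridine, THF, 0 °C
Reagents that add atoms: none
Why: Proposed new method: zerovalent nickel bound to the chiral N-heterocyclic carbene couples the terminal alkyne and the aldehyde oxidatively to an oxanickelacyclopentene, with the C–C bond formed at the unsubstituted alkyne carbon C3 because the tert-alkyl-substituted C2 prefers to sit on nickel; σ-bond metathesis with Et3SiH and C–H reductive elimination then release the (E)-allylic silyl ether and zerovalent nickel, and the carbene is meant to direct attack to the Re face of the carbonyl (C4 R; the matched ligand antipode is fixed in a first run). The closest known reaction type is the nickel/carbene/silane reductive macrocyclisation of ynals, which has not been shown for an α,β-epoxy aldehyde, for an eleven-membered carbocycle or with catalyst control of the new carbinol centre.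

Step 26
Reactants: 35 macrocyclic alcohol; 36 3-methylbut-2-enoyl chloride
Product: 37 bis-silylated ester (38 with tert-butyldimethylsilyl on C14–O and tert-butyldiphenylsilyl on C18–O)
Conditions: 36, pyridine, DMAP (cat.), CH2Cl2, 0 °C → rt
Reagents that add atoms: none
Why: DMAP-catalysed acylation with retention at C4; the weak base avoids deconjugation of the senecioyl group and Payne rearrangement of the epoxy alcohol.

Step 27
Reactants: 37 bis-silylated ester
Product: 38 (1R,2R,3E,5S,7E,11S)-8-(hydroxymethyl)-5-[(3R)-3-hydroxy-4-methylpent-4-en-1-yl]-1,5-dimethyl-12-oxabicyclo[9.1.0]dodeca-3,7-dien-2-yl 3-methylbut-2-enoate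
Conditions: Bu4NF, AcOH, THF, 0 °C → rt
Reagents that add atoms: none
Why: Fluoride-mediated desilylation, buffered with acetic acid, frees both hydroxyls without ester cleavage, acyl migration or epoxide opening.

## Compound list

1 | pent-4-ynoic acid | C#CCCC(=O)O | starting material
2 | N-methoxy-N-methylpent-4-ynamide | C#CCCC(=O)N(C)OC | intermediate
3 | prop-1-en-2-ylmagnesium bromide | CC(=C)[Mg]Br | starting material
4 | 2-methylhept-1-en-6-yn-3-one | C=C(C)C(=O)CCC#C | intermediate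
5 | (3R)-2-methylhept-1-en-6-yn-3-ol | C=C(C)[C@H](O)CCC#C | intermediate
6 | (3R)-3-(tert-butyldimethylsilyloxy)-2-methylhept-1-en-6-yne | C=C(C)[C@H](O[Si](C)(C)C(C)(C)C)CCC#C | intermediate
7 | [(1E,5R)-5-(tert-butyldimethylsilyloxy)-2,6-dimethylhepta-1,6-dien-1-yl]dimethylalumane (not isolated) | C=C(C)[C@H](O[Si](C)(C)C(C)(C)C)CC/C(C)=C/[Al](C)C | intermediate
8 | lithium butyl[(1E,5R)-5-(tert-butyldimethylsilyloxy)-2,6-dimethylhepta-1,6-dien-1-yl]dimethylaluminate (not isolated) | C=C(C)[C@H](O[Si](C)(C)C(C)(C)C)CC/C(C)=C/[Al-](C)(C)CCCC.[Li+] | intermediate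
9 | (2E,6R)-6-(tert-butyldimethylsilyloxy)-3,7-dimethylocta-2,7-dien-1-ol | C=C(C)[C@H](O[Si](C)(C)C(C)(C)C)CC/C(C)=C/CO | intermediate
10 | [(2R,3R)-3-[(3R)-3-(tert-butyldimethylsilyloxy)-4-methylpent-4-en-1-yl]-3-methyloxiran-2-yl]methanol | C=C(C)[C@H](O[Si](C)(C)C(C)(C)C)CC[C@@]1(C)O[C@@H]1CO | intermediate
11 | ethynyltrimethylsilane | C#C[Si](C)(C)C | starting material
12 | lithium (trimethylsilyl)acetylide (not isolated) | [Li]C#C[Si](C)(C)C | intermediate
13 | diethyl[(trimethylsilyl)ethynyl]aluminium | CC[Al](CC)C#C[Si](C)(C)C | intermediate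
14 | (2S,3R,6R)-6-(tert-butyldimethylsilyloxy)-3,7-dimethyl-3-[(trimethylsilyl)ethynyl]oct-7-ene-1,2-diol (not isolated) | C=C(C)[C@H](O[Si](C)(C)C(C)(C)C)CC[C@](C)(C#C[Si](C)(C)C)[C@H](O)CO | intermediate
15 | (2S,3R,6R)-6-(tert-butyldimethylsilyloxy)-3-ethynyl-3,7-dimethyloct-7-ene-1,2-diol | C=C(C)[C@H](O[Si](C)(C)C(C)(C)C)CC[C@](C)(C#C)[C@H](O)CO | intermediate
16 | (2R,5R)-5-(tert-butyldimethylsilyloxy)-2-ethynyl-2,6-dimethylhept-6-enal | C=C(C)[C@H](O[Si](C)(C)C(C)(C)C)CC[C@](C)(C#C)C=O | intermediate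
17 | (3R,6S)-3-(tert-butyldimethylsilyloxy)-6-ethynyl-8-methoxy-2,6-dimethylocta-1,7-diene (E/Z mixture at the enol ether) | C=C(C)[C@H](O[Si](C)(C)C(C)(C)C)CC[C@](C)(C#C)C=COC | intermediate
18 | (3S,6R)-6-(tert-butyldimethylsilyloxy)-3-ethynyl-3,7-dimethyloct-7-enal (fragment A) | C=C(C)[C@H](O[Si](C)(C)C(C)(C)C)CC[C@](C)(C#C)CC=O | intermediate
19 | propane-1,3-diol | OCCCO | starting material
20 | 3-(4-methoxybenzyloxy)propan-1-ol | COc1ccc(COCCCO)cc1 | intermediate
21 | 3-(4-methoxybenzyloxy)propanal | COc1ccc(COCCC=O)cc1 | intermediate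
22 | ethyl (2E)-5-(4-methoxybenzyloxy)-2-methylpent-2-enoate | CCOC(=O)/C(C)=C/CCOCc1ccc(OC)cc1 | intermediate
23 | (2E)-5-(4-methoxybenzyloxy)-2-methylpent-2-en-1-ol | OC/C(C)=C/CCOCc1ccc(OC)cc1 | intermediate
24 | [(2S,3S)-3-[2-(4-methoxybenzyloxy)ethyl]-2-methyloxiran-2-yl]methanol | OC[C@]1(C)O[C@H]1CCOCc2ccc(OC)cc2 | intermediate
25 | (2S,3S)-3-[2-(4-methoxybenzyloxy)ethyl]-2-methyl-2-(triethylsilyloxymethyl)oxirane | CC[Si](CC)(CC)OC[C@]1(C)O[C@H]1CCOCc2ccc(OC)cc2 | intermediate
26 | 2-[(2S,3S)-3-methyl-3-(triethylsilyloxymethyl)oxiran-2-yl]ethan-1-ol | CC[Si](CC)(CC)OC[C@]1(C)O[C@H]1CCO | intermediate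
27 | (2S,3S)-3-(2-iodoethyl)-2-methyl-2-(triethylsilyloxymethyl)oxirane | CC[Si](CC)(CC)OC[C@]1(C)O[C@H]1CCI | intermediate
28 | [1-ethoxy-4-[(2S,3S)-3-methyl-3-(triethylsilyloxymethyl)oxiran-2-yl]-1-oxobutan-2-yl]triphenylphosphonium iodide (not isolated; phosphorus-bearing carbon unspecified) | CC[Si](CC)(CC)OC[C@]1(C)O[C@H]1CCC(C(=O)OCC)[P+](c2ccccc2)(c2ccccc2)c2ccccc2.[I-] | intermediate
29 | ethyl 4-[(2S,3S)-3-methyl-3-(triethylsilyloxymethyl)oxiran-2-yl]-2-(triphenyl-λ5-phosphanylidene)butanoate (fragment B) | CC[Si](CC)(CC)OC[C@]1(C)O[C@H]1CCC(C(=O)OCC)=P(c2ccccc2)(c2ccccc2)c2ccccc2 | intermediate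
30 | ethyl (2E,5S,8R)-8-(tert-butyldimethylsilyloxy)-5-ethynyl-5,9-dimethyl-2-[2-[(2S,3S)-3-methyl-3-(triethylsilyloxymethyl)oxiran-2-yl]ethyl]deca-2,9-dienoate | C=C(C)[C@H](O[Si](C)(C)C(C)(C)C)CC[C@](C)(C#C)C/C=C(\CC[C@@H]1O[C@@]1(C)CO[Si](CC)(CC)CC)C(=O)OCC | intermediate
31 | (2E,5S,8R)-8-(tert-butyldimethylsilyloxy)-5-ethynyl-5,9-dimethyl-2-[2-[(2S,3S)-3-methyl-3-(triethylsilyloxymethyl)oxiran-2-yl]ethyl]deca-2,9-dien-1-ol | C=C(C)[C@H](O[Si](C)(C)C(C)(C)C)CC[C@](C)(C#C)C/C=C(\CC[C@@H]1O[C@@]1(C)CO[Si](CC)(CC)CC)CO | intermediate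
32 | tert-butyldiphenylsilyl ether of 31 at the allylic C18 oxygen | C=C(C)[C@H](O[Si](C)(C)C(C)(C)C)CC[C@](C)(C#C)C/C=C(\CC[C@@H]1O[C@@]1(C)CO[Si](CC)(CC)CC)CO[Si](c2ccccc2)(c2ccccc2)C(C)(C)C | intermediate
33 | (2R,3S)-3-[(3E,6S,9R)-9-(tert-butyldimethylsilyloxy)-3-(tert-butyldiphenylsilyloxymethyl)-6-ethynyl-6,10-dimethylundeca-3,10-dien-1-yl]-2-methyloxirane-2-carbaldehyde | C=C(C)[C@H](O[Si](C)(C)C(C)(C)C)CC[C@](C)(C#C)C/C=C(\CC[C@@H]1O[C@@]1(C)C=O)CO[Si](c2ccccc2)(c2ccccc2)C(C)(C)C | intermediate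
34 | macrocyclic tris-silyl ether: skeleton and configuration of 38 with C4–OSiEt3, C14–OSi(t-Bu)Me2 and C18–OSi(t-Bu)Ph2 (not isolated) | C=C(C)[C@H](O[Si](C)(C)C(C)(C)C)CC[C@]1(C)/C=C/[C@@H](O[Si](CC)(CC)CC)[C@]2(C)O[C@H]2CC/C(CO[Si](c3ccccc3)(c3ccccc3)C(C)(C)C)=C\C1 | intermediate
35 | macrocyclic alcohol: skeleton and configuration of 38 with free C4–OH, C14–OSi(t-Bu)Me2 and C18–OSi(t-Bu)Ph2 | C=C(C)[C@H](O[Si](C)(C)C(C)(C)C)CC[C@]1(C)/C=C/[C@@H](O)[C@]2(C)O[C@H]2CC/C(CO[Si](c3ccccc3)(c3ccccc3)C(C)(C)C)=C\C1 | intermediate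
36 | 3-methylbut-2-enoyl chloride | CC(C)=CC(=O)Cl | starting material
37 | bis-silylated ester: 38 with C14–OSi(t-Bu)Me2 and C18–OSi(t-Bu)Ph2 | C=C(C)[C@H](O[Si](C)(C)C(C)(C)C)CC[C@]1(C)/C=C/[C@@H](OC(=O)C=C(C)C)[C@]2(C)O[C@H]2CC/C(CO[Si](c3ccccc3)(c3ccccc3)C(C)(C)C)=C\C1 | intermediate
38 | (1R,2R,3E,5S,7E,11S)-8-(hydroxymethyl)-5-[(3R)-3-hydroxy-4-methylpent-4-en-1-yl]-1,5-dimethyl-12-oxabicyclo[9.1.0]dodeca-3,7-dien-2-yl 3-methylbut-2-enoate | C=C(C)[C@H](O)CC[C@]1(C)/C=C/[C@@H](OC(=O)C=C(C)C)[C@]2(C)O[C@H]2CC/C(CO)=C\C1 | target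

## Step count and risks

Total: 27 steps. Longest linear sequence: 17 steps (steps 1–6, 8–11 and 21–27); the fragment B branch is 9 + 7 = 16 and step 7 is a one-step side branch.

Steps most likely to fail:

(a) Step 25, the proposed ring closure. Ni(cod)2 may reduce or open the α,β-epoxy aldehyde, the alkyne may oligomerise, or the C4 epimer may dominate. The fallback uses known chemistry and a different bond-forming mode. It sets out from 32. Hydrozirconation of the terminal alkyne with Cp2Zr(H)Cl (THF, rt) gives the alkenylzirconocene chloride F1, which is iodinated in the same flask (I2, 0 °C) to the (E)-vinyl iodide F2. Swern oxidation as in step 24 converts CH2OSiEt3 into the aldehyde and gives the iodo epoxy aldehyde F3. A Nozaki–Hiyama–Kishi macrocyclisation (CrCl2, NiCl2 1 mol %, DMSO/THF, 1 mM, rt, with a chiral oxazoline–sulfonamide ligand on chromium to steer the alkenylchromium to the Re face) forms C3–C4 and comes back to the route at 35.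

(b) Step 8, the alkynylalane opening that creates the quaternary centre. Attack at the tertiary carbon may be incomplete or accompanied by rearrangement. The fallback reverses the roles: the alkyne is placed first and methyl is delivered as the nucleophile. It sets out from 6. n-BuLi (THF, −78 °C) gives the lithium acetylide F4, which methyl chloroformate acylates to the ynoate F5. Pd(OAc)2/tris(2,6-dimethoxyphenyl)phosphine-catalysed syn addition of the C–H bond of 11 across the ynoate gives the (E)-enynoate F6 (alkynyl on C3, trans to the ester). Reduction with i-Bu2AlH gives the enynol F7, and Sharpless epoxidation with D-(−)-diethyl tartrate gives the epoxy alcohol F8. AlMe3 (hexane/CH2Cl2, −30 → 0 °C) then delivers methyl with inversion to the tertiary propargylic carbon. The route is rejoined at 14, which is desilylated as in step 8.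

(c) Step 20, alkylation of the stabilised ylide by the epoxy iodide. It may be slow, leave unalkylated ylide, or open the epoxide with iodide at 70 °C. The fallback replaces the ylide route by a cross-coupling and sets out from 18 and 27. Ph3P=CHCO2Et and N-iodosuccinimide (CH2Cl2, −20 °C) give the iodo ylide F9, which olefinates 18 (K2CO3, rt) to the (Z)-α-iodo enoate F10 (iodine cis to C11, ester trans). Zinc insertion into 27 (Zn dust, LiCl, THF, rt) gives the alkylzinc iodide F11. Negishi coupling (Pd(dppf)Cl2, THF, rt) replaces iodine by the alkyl chain with retention and comes back to the route at 30.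

Further compounds
F1 | step 25 | alkenylzirconocene chloride from 32 (C≡CH converted into (E)-CH=CH–ZrCp2Cl; not isolated) | C=C(C)[C@H](O[Si](C)(C)C(C)(C)C)CC[C@](C)(/C=C/[Zr](Cl)(C1C=CC=C1)C1C=CC=C1)C/C=C(\CC[C@@H]1O[C@@]1(C)CO[Si](CC)(CC)CC)CO[Si](c2ccccc2)(c2ccccc2)C(C)(C)C
F2 | step 25 | (E)-vinyl iodide (32 with C≡CH replaced by (E)-CH=CHI) | C=C(C)[C@H](O[Si](C)(C)C(C)(C)C)CC[C@](C)(/C=C/I)C/C=C(\CC[C@@H]1O[C@@]1(C)CO[Si](CC)(CC)CC)CO[Si](c2ccccc2)(c2ccccc2)C(C)(C)C
F3 | step 25 | iodo epoxy aldehyde (33 with C≡CH replaced by (E)-CH=CHI) | C=C(C)[C@H](O[Si](C)(C)C(C)(C)C)CC[C@](C)(/C=C/I)C/C=C(\CC[C@@H]1O[C@@]1(C)C=O)CO[Si](c2ccccc2)(c2ccccc2)C(C)(C)C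
F4 | step 8 | lithium acetylide of 6 (not isolated) | C=C(C)[C@H](O[Si](C)(C)C(C)(C)C)CCC#C[Li]
F5 | step 8 | methyl (6R)-6-(tert-butyldimethylsilyloxy)-7-methyloct-7-en-2-ynoate | C=C(C)[C@H](O[Si](C)(C)C(C)(C)C)CCC#CC(=O)OC
F6 | step 8 | methyl (2E,6R)-6-(tert-butyldimethylsilyloxy)-7-methyl-3-[(trimethylsilyl)ethynyl]octa-2,7-dienoate | C=C(C)[C@H](O[Si](C)(C)C(C)(C)C)CC/C(C#C[Si](C)(C)C)=C\C(=O)OC
F7 | step 8 | (2E,6R)-6-(tert-butyldimethylsilyloxy)-7-methyl-3-[(trimethylsilyl)ethynyl]octa-2,7-dien-1-ol | C=C(C)[C@H](O[Si](C)(C)C(C)(C)C)CC/C(C#C[Si](C)(C)C)=C\CO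
F8 | step 8 | [(2R,3R)-3-[(3R)-3-(tert-butyldimethylsilyloxy)-4-methylpent-4-en-1-yl]-3-[(trimethylsilyl)ethynyl]oxiran-2-yl]methanol | C=C(C)[C@H](O[Si](C)(C)C(C)(C)C)CC[C@]1(C#C[Si](C)(C)C)O[C@@H]1CO
F9 | step 20 | ethyl iodo(triphenyl-λ5-phosphanylidene)acetate (not isolated) | CCOC(=O)C(I)=P(c1ccccc1)(c1ccccc1)c1ccccc1
F10 | step 20 | ethyl (2Z,5S,8R)-8-(tert-butyldimethylsilyloxy)-5-ethynyl-2-iodo-5,9-dimethyldeca-2,9-dienoate | C=C(C)[C@H](O[Si](C)(C)C(C)(C)C)CC[C@](C)(C#C)C/C=C(\I)C(=O)OCC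
F11 | step 20 | [2-[(2S,3S)-3-methyl-3-(triethylsilyloxymethyl)oxiran-2-yl]ethyl]zinc iodide | CC[Si](CC)(CC)OC[C@]1(C)O[C@H]1CC[Zn]I
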